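**Plan**

1. Labels: ring A = 3,5-dioxygenated phenoxy ring; ring B = pentaoxygenated dioxin ring (B1 carries the ether to ring A, B2 and B4 the hydroxyls, B3 is CH, B5 and B6 the dioxin oxygens); ring C = ring shared by dioxin and furan; ring D = outer dihydroxy ring. Dibenzofuran locants are C1–C4 (ring D) and C6–C9 (ring C), so the dioxin ethers are C9–O–B5 and C8–O–B6.
2. Enabling feature: ring D has oxygen on C1 (beside the ring-fusion carbon C9b) and on C3, with C2 and C4 as CH. C1–C4 is thus a buta-1,3-diene oxygenated twice at one terminus and once at C3, and C4a/C9b are C2/C3 of a benzofuran whose C3 can carry a nitro group that leaves as HNO2.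
3. Retrosynthetic cuts: (a) seven O–CH3 bonds; (b) the ether C8–O–B6 (copper-catalysed ring closure); (c) the ethers C9–O–B5 and B1–O–ring A (two SNAr reactions on 5-bromo-4,6-difluoroisophthalaldehyde, whose formyl groups later become the B2 and B4 hydroxyls); (d) C4–C4a and C1–C9b of ring D (Diels–Alder); (e) O1–C2 and C2–C3 of the furan (orthoformate carbon).
4. Forward order: ring C (3,4,5-trimethoxyphenol) → furan ring → ring D → ring B, already carrying ring A, joined at O9 → dioxin ring closed at O8 → all methyl ethers removed.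
5. Stereochemistry: the target has no stereocentre, so only orientation must be controlled. The nitro group fixes the regiochemistry of the cycloaddition. An aldehyde-directed BCl3 demethylation sets O9 and O8 apart from O7 (benzyl on O9, methoxymethyl on O8). Dakin oxidation before the second ether closure excludes Smiles scrambling.

Key step: step 12

Remark (assumption): the dibenzofuran locants of the key-step product are kept in the names of all later intermediates regardless of nomenclature priority. The silyl ketene acetal diene is used as its E/Z mixture, because its geometry and all transient stereocentres of the cycloadduct are destroyed on aromatisation.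

**Route**

Step 1
Reactants: 1 3,4,5-trimethoxyphenol
Product: 2 6-hydroxy-2,3,4-trimethoxybenzaldehyde
Conditions: MgCl2, Et3N, (CH2O)n, MeCN, reflux; then 1 M HCl
Reagents that add atoms: paraformaldehyde (formaldehyde) C=O
Why: Magnesium-mediated ortho-formylation of a phenol, in which the magnesium phenoxide delivers formaldehyde to an ortho carbon and a second equivalent oxidises the benzylic alkoxide; the two ortho positions of 1 are equivalent, so only one aldehyde can form.

Step 2
Reactants: 2 6-hydroxy-2,3,4-trimethoxybenzaldehyde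
Product: 3 2-formyl-3,4,5-trimethoxyphenyl methanesulfonate
Conditions: MsCl, Et3N, CH2Cl2, 0 °C
Reagents that add atoms: methanesulfonyl chloride CS(=O)(=O)Cl
Why: Standard sulfonylation of a phenol; the mesylate removes the chelating hydroxyl so that step 3 can only engage the methoxy side of the aldehyde, and it later shields the ring from the peroxide of step 7.

Step 3
Reactants: 3 2-formyl-3,4,5-trimethoxyphenyl methanesulfonate
Product: 4 2-formyl-3,4-dihydroxy-5-methoxyphenyl methanesulfonate
Conditions: BCl3 (3.5 equiv), CH2Cl2, 0 °C to rt; then H2O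
Reagents that add atoms: none
Why: Chelation-controlled ether cleavage by BCl3, in which the aldehyde–boron chelate cleaves the ortho 3-methoxy group and the resulting aryloxyboron chloride relays cleavage to the 4-methoxy group (as in the conversion of 2,3,4-trimethoxybenzaldehyde into 2,3-dihydroxy-4-methoxybenzaldehyde), while the 5-methoxy group and the sulfonate are untouched.

Step 4
Reactants: 4 2-formyl-3,4-dihydroxy-5-methoxyphenyl methanesulfonate
Product: 5 2-formyl-3-hydroxy-5-methoxy-4-(methoxymethoxy)phenyl methanesulfonate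
Conditions: NaH (2.05 equiv), DMF, 0 °C; MOMCl (1.0 equiv), −20 to 0 °C; then AcOH
Reagents that add atoms: chloromethyl methyl ether COCCl
Why: Williamson etherification of the catechol dianion; the 3-oxide is tied up in the chelate with the formyl group, so the more nucleophilic 4-oxide (the future O8) is alkylated selectively, as established for dianions of 2,3-dihydroxybenzaldehydes.

Step 5
Reactants: 5 2-formyl-3-hydroxy-5-methoxy-4-(methoxymethoxy)phenyl methanesulfonate
Product: 6 3-(benzyloxy)-2-formyl-5-methoxy-4-(methoxymethoxy)phenyl methanesulfonate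
Conditions: BnBr, K2CO3, DMF, 50 °C
Reagents that add atoms: benzyl bromide BrCc1ccccc1
Why: Williamson etherification of the remaining hydrogen-bonded 3-hydroxyl (the future bay oxygen O9) under carbonate conditions that leave the aryl mesylate intact.

Step 6
Reactants: 6 3-(benzyloxy)-2-formyl-5-methoxy-4-(methoxymethoxy)phenyl methanesulfonate
Product: 7 3-(benzyloxy)-2-[(E)-(hydroxyimino)methyl]-5-methoxy-4-(methoxymethoxy)phenyl methanesulfonate
Conditions: NH2OH·HCl, NaOAc, EtOH/H2O, rt
Reagents that add atoms: hydroxylamine hydrochloride NO.Cl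
Why: Oxime condensation of an aryl aldehyde under acetate buffer, mild enough for the acetal and the sulfonate.

Step 7
Reactants: 7 3-(benzyloxy)-2-[(E)-(hydroxyimino)methyl]-5-methoxy-4-(methoxymethoxy)phenyl methanesulfonate
Product: 8 3-(benzyloxy)-5-methoxy-4-(methoxymethoxy)-2-(nitromethyl)phenyl methanesulfonate
Conditions: NaBO3·4H2O, AcOH, 55 °C
Reagents that add atoms: sodium perborate [Na+].[Na+].O[B-]1(O)OO[B-](O)(O)OO1
Why: Perborate/acetic acid oxidation of an aldoxime at nitrogen to the aci-nitro compound, which tautomerises to the primary nitroalkane; the sulfonate keeps the arene electron-poor enough to resist the peroxide, and acetic acid alone does not cleave the aryl methoxymethyl ether.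

Step 8
Reactants: 8 3-(benzyloxy)-5-methoxy-4-(methoxymethoxy)-2-(nitromethyl)phenyl methanesulfonate
Product: 9 3-(benzyloxy)-5-methoxy-4-(methoxymethoxy)-2-(nitromethyl)phenol
Conditions: LiN(iPr)2 (4 equiv), THF, −78 °C; then AcOH, −78 °C
Reagents that add atoms: none
Why: Base-induced E1cB cleavage of an aryl methanesulfonate (expulsion of sulfene) frees the phenoxide at low temperature without a nucleophile at sulfur, while the nitro group is stored as its lithium nitronate and returned by the acetic acid quench; 9 is used at once.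

Step 9
Reactants: 9 3-(benzyloxy)-5-methoxy-4-(methoxymethoxy)-2-(nitromethyl)phenol
Product: 10 4-(benzyloxy)-6-methoxy-5-(methoxymethoxy)-3-nitro-1-benzofuran
Conditions: HC(OEt)3, pyridinium p-toluenesulfonate (cat.), toluene, 100 °C, removal of EtOH
Reagents that add atoms: triethyl orthoformate CCOC(OCC)OCC
Why: Proposed new method: under mild acid the nitronic acid tautomer of 9 should be C-alkylated by the diethoxycarbenium ion, the phenol should close 5-exo-trig onto the derived oxocarbenium carbon, and E1cB loss of ethanol (the hydrogen alpha to nitro is acidic) should give the aromatic furan; the closest known reactions are the orthoformate annulation of 2-hydroxy-omega-nitroacetophenones to 3-nitrochromones and the formylation–cyclodehydration of 2-hydroxyphenylacetates to benzofuran-3-carboxylates.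

Step 10
Reactants: 11 methyl acetoacetate
Product: 12 methyl (E)-3-methoxybut-2-enoate
Conditions: HC(OMe)3, H2SO4 (cat.), MeOH, rt
Reagents that add atoms: trimethyl orthoformate COC(OC)OC
Why: Acid-catalysed enol ether formation from a beta-keto ester (ketalisation, then loss of methanol) gives the conjugated E enoate.

Step 11
Reactants: 12 methyl (E)-3-methoxybut-2-enoate
Product: 13 1,3-dimethoxy-1-(trimethylsilyloxy)buta-1,3-diene (Brassard diene)
Conditions: LiN(iPr)2, THF, −78 °C; Me3SiCl
Reagents that add atoms: chlorotrimethylsilane C[Si](C)(C)Cl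
Why: Vinylogous deprotonation of the gamma-methyl group and O-silylation of the dienolate give the silyl ketene acetal diene.

Step 12
Reactants: 10 4-(benzyloxy)-6-methoxy-5-(methoxymethoxy)-3-nitro-1-benzofuran; 13 1,3-dimethoxy-1-(trimethylsilyloxy)buta-1,3-diene (4 equiv)
Product: 17 9-(benzyloxy)-3,7-dimethoxy-8-(methoxymethoxy)dibenzofuran-1-ol, via cis-fused nitro cycloadduct 14 (not isolated), via dihydrodibenzofuran silyl ketal 15 (not isolated), via aryl trimethylsilyl ether 16 (not isolated)
Conditions: toluene, 130 °C, sealed tube; then K2CO3 (cat.), MeOH, rt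
Reagents that add atoms: none
Why: The reaction is a strongly asynchronous polar [4+2] cycloaddition: the CH2 terminus of 13 attacks furan C2 of 10 (beta to the nitro group), the nitronate carbon C3 then bonds to the silyloxy(methoxy)carbenium carbon to give 14, thermal loss of HNO2 restores the furan (15), 1,4-loss of methanol aromatises ring D (16) and methanolysis frees the phenol. The closest known reaction type is the thermal cycloaddition of nitrobenzofurans with 1-methoxy-3-(trimethylsilyloxy)butadiene, which gives hydroxydibenzofurans after extrusion of nitrous acid, together with benzannulations of this ketene acetal diene with haloquinones. Ring D, a six-membered carbocycle, closes by the intermolecular [4+2] mode, the second bond being in the stepwise limit a 6-exo-trig attack of the nitronate carbon on the oxocarbenium ion. The 4a and 9b centres of 14 are cis through suprafacial addition, but they and the ketal carbon are erased on aromatisation, so no stereocentre needs control. The selectivity needed is orientation, and the nitro group at C3 secures it by making C2 the electrophilic partner of the nucleophilic CH2 terminus, which places the ketene acetal oxygen on C1 beside C9b and the methoxy group on C3. The benzyloxy group peri to the nitro group and the three donor groups lower the reactivity, hence the excess of diene and the temperature; collapse of the ketal with loss of silanol instead of methanol would give the 1-methyl ether, which converges with the main line after step 13.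

Step 13
Reactants: 17 9-(benzyloxy)-3,7-dimethoxy-8-(methoxymethoxy)dibenzofuran-1-ol
Product: 18 9-(benzyloxy)-1,3,7-trimethoxy-8-(methoxymethoxy)dibenzofuran
Conditions: MeI, K2CO3, acetone, reflux
Reagents that add atoms: iodomethane CI
Why: Williamson methylation of the C1 phenol, so that the only hydroxyl liberated in the next step is the bay one.

Step 14
Reactants: 18 9-(benzyloxy)-1,3,7-trimethoxy-8-(methoxymethoxy)dibenzofuran
Product: 19 1,3,7-trimethoxy-8-(methoxymethoxy)dibenzofuran-9-ol
Conditions: H2 (1 atm), Pd/C, EtOAc/MeOH, rt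
Reagents that add atoms: none
Why: Hydrogenolysis of the benzyl ether frees only O9–H, the methoxymethyl acetal and the methyl ethers being inert to hydrogen on palladium.

Step 15
Reactants: 20 2-bromo-1,3-difluorobenzene
Product: 21 3-bromo-2,4-difluorobenzaldehyde
Conditions: LiN(iPr)2, THF, −78 °C; DMF; then 1 M HCl
Reagents that add atoms: N,N-dimethylformamide CN(C)C=O
Why: Fluorine-directed ortho-lithiation with a lithium amide at low temperature (no benzyne formation or halogen migration) followed by formylation with DMF.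

Step 16
Reactants: 21 3-bromo-2,4-difluorobenzaldehyde
Product: 22 2-(3-bromo-2,4-difluorophenyl)-1,3-dioxolane
Conditions: HOCH2CH2OH, TsOH (cat.), toluene, reflux, Dean–Stark
Reagents that add atoms: ethylene glycol OCCO
Why: Acid-catalysed acetalisation protects the aldehyde for the second metalation.

Step 17
Reactants: 22 2-(3-bromo-2,4-difluorophenyl)-1,3-dioxolane
Product: 24 5-bromo-4,6-difluorobenzene-1,3-dicarbaldehyde, via dioxolane-protected monoaldehyde 23 (not isolated)
Conditions: LiN(iPr)2, THF, −78 °C; DMF; then 2 M HCl, THF, rt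
Reagents that add atoms: N,N-dimethylformamide CN(C)C=O
Why: A second fluorine-directed ortho-lithiation/formylation at the position ortho to the other fluorine, with hydrolysis of the dioxolane in the acidic work-up.

Step 18
Reactants: 24 5-bromo-4,6-difluorobenzene-1,3-dicarbaldehyde (2 equiv); 25 3,5-dimethoxyphenol
Product: 26 5-bromo-4-(3,5-dimethoxyphenoxy)-6-fluorobenzene-1,3-dicarbaldehyde
Conditions: K2CO3, DMF, 0 °C to rt
Reagents that add atoms: none
Why: Nucleophilic aromatic substitution of a fluoride that is ortho and para to the two formyl groups; the two activated fluorides of 24 are equivalent, the bromide (meta to both formyl groups) is inert, and the excess of 24 limits double substitution.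

Step 19
Reactants: 19 1,3,7-trimethoxy-8-(methoxymethoxy)dibenzofuran-9-ol; 26 5-bromo-4-(3,5-dimethoxyphenoxy)-6-fluorobenzene-1,3-dicarbaldehyde
Product: 27 5-bromo-4-(3,5-dimethoxyphenoxy)-6-{[1,3,7-trimethoxy-8-(methoxymethoxy)dibenzofuran-9-yl]oxy}benzene-1,3-dicarbaldehyde
Conditions: Cs2CO3, DMF, 60 °C
Reagents that add atoms: none
Why: Nucleophilic aromatic substitution of the remaining activated fluoride by the bay phenoxide forms the C9–O–B5 ether; with O8 blocked there is no second phenoxide, so no Smiles rearrangement can exchange the two catechol oxygens.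

Step 20
Reactants: 27 5-bromo-4-(3,5-dimethoxyphenoxy)-6-{[1,3,7-trimethoxy-8-(methoxymethoxy)dibenzofuran-9-yl]oxy}benzene-1,3-dicarbaldehyde
Product: 29 5-bromo-4-(3,5-dimethoxyphenoxy)-6-{[1,3,7-trimethoxy-8-(methoxymethoxy)dibenzofuran-9-yl]oxy}benzene-1,3-diol, via bis(formate) ester 28 (not isolated)
Conditions: mCPBA, CH2Cl2, 0 °C to rt; then K2CO3 (cat.), MeOH, rt
Reagents that add atoms: 3-chloroperbenzoic acid OOC(=O)c1cccc(Cl)c1
Why: Baeyer–Villiger (Dakin-type) oxidation of two aryl aldehydes that each have an ortho and a para aryloxy donor, so the aryl group migrates, followed by methanolysis of the formates; this installs the B2 and B4 oxygens and removes the groups that would activate ring B towards Smiles rearrangement once O8 is freed.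

Step 21
Reactants: 29 5-bromo-4-(3,5-dimethoxyphenoxy)-6-{[1,3,7-trimethoxy-8-(methoxymethoxy)dibenzofuran-9-yl]oxy}benzene-1,3-diol
Product: 30 9-[2-bromo-3-(3,5-dimethoxyphenoxy)-4,6-dimethoxyphenoxy]-1,3,7-trimethoxy-8-(methoxymethoxy)dibenzofuran
Conditions: MeI, K2CO3, DMF, rt
Reagents that add atoms: iodomethane CI
Why: Williamson methylation of both phenols gives an oxidation-stable ring B for the copper step.

Step 22
Reactants: 30 9-[2-bromo-3-(3,5-dimethoxyphenoxy)-4,6-dimethoxyphenoxy]-1,3,7-trimethoxy-8-(methoxymethoxy)dibenzofuran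
Product: 31 9-[2-bromo-3-(3,5-dimethoxyphenoxy)-4,6-dimethoxyphenoxy]-1,3,7-trimethoxydibenzofuran-8-ol
Conditions: HCl (cat.), MeOH/THF, 50 °C
Reagents that add atoms: none
Why: Acid-catalysed acetal exchange cleaves the methoxymethyl ether without touching aryl methyl ethers, diaryl ethers or the aryl bromide.

Step 23
Reactants: 31 9-[2-bromo-3-(3,5-dimethoxyphenoxy)-4,6-dimethoxyphenoxy]-1,3,7-trimethoxydibenzofuran-8-ol
Product: 32 hepta-O-methyl ether of the target (methoxy on C1, C3, C7, B2, B4 and on both free positions of ring A; dioxin ethers C9–O–B5 and C8–O–B6)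
Conditions: CuI (20 mol%), picolinic acid (40 mol%), K3PO4, DMSO, 110 °C
Reagents that add atoms: none
Why: Intramolecular copper-catalysed Ullmann diaryl ether synthesis closes the six-membered dioxin ring by attack of the O8 phenoxide on the bromine-bearing B6; the now electron-rich ring B cannot undergo Smiles exchange, so the regiochemistry set in step 19 is kept.

Step 24
Reactants: 32 hepta-O-methyl ether of the target
Product: 33 CNP0256302.0 (target)
Conditions: BBr3 (excess), CH2Cl2, −78 °C to rt; then MeOH/H2O, under argon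
Reagents that add atoms: none
Why: Exhaustive Lewis acid demethylation of the seven aryl methyl ethers by BBr3, which does not cleave the diaryl ether, dioxin or furan C–O bonds.

**Compound list**

1 | 3,4,5-trimethoxyphenol | COc1cc(O)cc(OC)c1OC | starting material
2 | 6-hydroxy-2,3,4-trimethoxybenzaldehyde | O=Cc1c(O)cc(OC)c(OC)c1OC | intermediate
3 | 2-formyl-3,4,5-trimethoxyphenyl methanesulfonate | CS(=O)(=O)Oc1cc(OC)c(OC)c(OC)c1C=O | intermediate
4 | 2-formyl-3,4-dihydroxy-5-methoxyphenyl methanesulfonate | CS(=O)(=O)Oc1cc(OC)c(O)c(O)c1C=O | intermediate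
5 | 2-formyl-3-hydroxy-5-methoxy-4-(methoxymethoxy)phenyl methanesulfonate | CS(=O)(=O)Oc1cc(OC)c(OCOC)c(O)c1C=O | intermediate
6 | 3-(benzyloxy)-2-formyl-5-methoxy-4-(methoxymethoxy)phenyl methanesulfonate | CS(=O)(=O)Oc1cc(OC)c(OCOC)c(OCc2ccccc2)c1C=O | intermediate
7 | 3-(benzyloxy)-2-[(E)-(hydroxyimino)methyl]-5-methoxy-4-(methoxymethoxy)phenyl methanesulfonate | CS(=O)(=O)Oc1cc(OC)c(OCOC)c(OCc2ccccc2)c1/C=N/O | intermediate
8 | 3-(benzyloxy)-5-methoxy-4-(methoxymethoxy)-2-(nitromethyl)phenyl methanesulfonate | CS(=O)(=O)Oc1cc(OC)c(OCOC)c(OCc2ccccc2)c1C[N+](=O)[O-] | intermediate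
9 | 3-(benzyloxy)-5-methoxy-4-(methoxymethoxy)-2-(nitromethyl)phenol | Oc1cc(OC)c(OCOC)c(OCc2ccccc2)c1C[N+](=O)[O-] | intermediate
10 | 4-(benzyloxy)-6-methoxy-5-(methoxymethoxy)-3-nitro-1-benzofuran | COCOc1c(OC)cc2occ([N+](=O)[O-])c2c1OCc1ccccc1 | intermediate (key-step precursor)
11 | methyl acetoacetate | COC(=O)CC(C)=O | starting material
12 | methyl (E)-3-methoxybut-2-enoate | COC(=O)/C=C(\C)OC | intermediate
13 | 1,3-dimethoxy-1-(trimethylsilyloxy)buta-1,3-diene (E/Z mixture at the ketene acetal) | COC(=C)C=C(OC)O[Si](C)(C)C | intermediate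
14 | 9-(benzyloxy)-1,3,7-trimethoxy-8-(methoxymethoxy)-9b-nitro-1-(trimethylsilyloxy)-1,4,4a,9b-tetrahydrodibenzofuran (racemic, 4a-H and 9b-NO2 cis, ketal carbon unassigned) | [O-][N+](=O)[C@]12c3c(OCc4ccccc4)c(OCOC)c(OC)cc3O[C@H]1CC(OC)=CC2(OC)O[Si](C)(C)C | intermediate (not isolated)
15 | 9-(benzyloxy)-1,3,7-trimethoxy-8-(methoxymethoxy)-1-(trimethylsilyloxy)-1,4-dihydrodibenzofuran (racemic) | COC1=CC(OC)(O[Si](C)(C)C)c2c(C1)oc1cc(OC)c(OCOC)c(OCc3ccccc3)c21 | intermediate (not isolated)
16 | 9-(benzyloxy)-3,7-dimethoxy-8-(methoxymethoxy)-1-(trimethylsilyloxy)dibenzofuran | COc1cc(O[Si](C)(C)C)c2c(c1)oc1cc(OC)c(OCOC)c(OCc3ccccc3)c12 | intermediate (not isolated)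
17 | 9-(benzyloxy)-3,7-dimethoxy-8-(methoxymethoxy)dibenzofuran-1-ol | COc1cc(O)c2c(c1)oc1cc(OC)c(OCOC)c(OCc3ccccc3)c12 | intermediate (key-step product)
18 | 9-(benzyloxy)-1,3,7-trimethoxy-8-(methoxymethoxy)dibenzofuran | COc1cc(OC)c2c(c1)oc1cc(OC)c(OCOC)c(OCc3ccccc3)c12 | intermediate
19 | 1,3,7-trimethoxy-8-(methoxymethoxy)dibenzofuran-9-ol | COc1cc(OC)c2c(c1)oc1cc(OC)c(OCOC)c(O)c12 | intermediate
20 | 2-bromo-1,3-difluorobenzene | Fc1cccc(F)c1Br | starting material
21 | 3-bromo-2,4-difluorobenzaldehyde | O=Cc1ccc(F)c(Br)c1F | intermediate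
22 | 2-(3-bromo-2,4-difluorophenyl)-1,3-dioxolane | Fc1ccc(C2OCCO2)c(F)c1Br | intermediate
23 | 3-bromo-5-(1,3-dioxolan-2-yl)-2,4-difluorobenzaldehyde | O=Cc1cc(C2OCCO2)c(F)c(Br)c1F | intermediate (not isolated)
24 | 5-bromo-4,6-difluorobenzene-1,3-dicarbaldehyde | O=Cc1cc(C=O)c(F)c(Br)c1F | intermediate
25 | 3,5-dimethoxyphenol | COc1cc(O)cc(OC)c1 | starting material
26 | 5-bromo-4-(3,5-dimethoxyphenoxy)-6-fluorobenzene-1,3-dicarbaldehyde | COc1cc(OC)cc(Oc2c(C=O)cc(C=O)c(F)c2Br)c1 | intermediate
27 | 5-bromo-4-(3,5-dimethoxyphenoxy)-6-{[1,3,7-trimethoxy-8-(methoxymethoxy)dibenzofuran-9-yl]oxy}benzene-1,3-dicarbaldehyde | COc1cc(OC)cc(Oc2c(C=O)cc(C=O)c(Oc3c(OCOC)c(OC)cc4oc5cc(OC)cc(OC)c5c34)c2Br)c1 | intermediate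
28 | 5-bromo-4-(3,5-dimethoxyphenoxy)-6-{[1,3,7-trimethoxy-8-(methoxymethoxy)dibenzofuran-9-yl]oxy}benzene-1,3-diyl diformate | COc1cc(OC)cc(Oc2c(OC=O)cc(OC=O)c(Oc3c(OCOC)c(OC)cc4oc5cc(OC)cc(OC)c5c34)c2Br)c1 | intermediate (not isolated)
29 | 5-bromo-4-(3,5-dimethoxyphenoxy)-6-{[1,3,7-trimethoxy-8-(methoxymethoxy)dibenzofuran-9-yl]oxy}benzene-1,3-diol | COc1cc(OC)cc(Oc2c(O)cc(O)c(Oc3c(OCOC)c(OC)cc4oc5cc(OC)cc(OC)c5c34)c2Br)c1 | intermediate
30 | 9-[2-bromo-3-(3,5-dimethoxyphenoxy)-4,6-dimethoxyphenoxy]-1,3,7-trimethoxy-8-(methoxymethoxy)dibenzofuran | COc1cc(OC)cc(Oc2c(OC)cc(OC)c(Oc3c(OCOC)c(OC)cc4oc5cc(OC)cc(OC)c5c34)c2Br)c1 | intermediate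
31 | 9-[2-bromo-3-(3,5-dimethoxyphenoxy)-4,6-dimethoxyphenoxy]-1,3,7-trimethoxydibenzofuran-8-ol | COc1cc(OC)cc(Oc2c(OC)cc(OC)c(Oc3c(O)c(OC)cc4oc5cc(OC)cc(OC)c5c34)c2Br)c1 | intermediate
32 | hepta-O-methyl ether of the target | COc1cc(OC)cc(Oc2c(OC)cc(OC)c3c2Oc2c(OC)cc4oc5cc(OC)cc(OC)c5c4c2O3)c1 | intermediate
33 | CNP0256302.0 | Oc1cc(O)cc(Oc2c(O)cc(O)c3c2Oc2c(O)cc4oc5cc(O)cc(O)c5c4c2O3)c1 | target

**Step count**

Total: 24 steps. Longest linear sequence: 18 steps (steps 1–9, 12–14 and 19–24).

**Steps most likely to fail**

Step 9 (proposed new method). The electron-rich 2-(nitromethyl)phenol may expel nitrite through an ortho-quinone methide, or the orthoester may O-alkylate the phenol faster than it C-formylates the weakly nucleophilic nitronic acid. The fallback uses known chemistry, sets out from 8 (before the phenol is freed) and returns at 10. Condensation of 8 with N,N-dimethylformamide dimethyl acetal (DMF, 90 °C), a standard reaction of arylnitromethanes, should give the push-pull nitro enamine 3-(benzyloxy)-2-[(E)-2-(dimethylamino)-1-nitroethenyl]-5-methoxy-4-(methoxymethoxy)phenyl methanesulfonate F1, which has no acidic C–H. LiN(iPr)2 at −78 °C then removes the sulfonate as in step 8, and warming with AcOH lets the phenol add to the iminium tautomer and expel dimethylamine, the oxygen counterpart of the enamine ring closure of the Leimgruber–Batcho indole synthesis. Compound 10 is thus reached without 9 ever being handled.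

Step 12 (key step). After the first bond is made at furan C2, ring closure at the nitro-bearing carbon, which lies peri to the benzyloxy group, may be too slow, so that silyl transfer to the nitronate or thermal decay of the diene intercepts the zwitterion. The fallback sets out from 10 and 13, returns at 17, and makes the same two bonds one after the other:
- Vinylogous Mukaiyama–Michael addition of 13 to 10 (Me3SiOTf cat., CH2Cl2, −78 °C; aqueous work-up) should give methyl (E)-4-[4-(benzyloxy)-6-methoxy-5-(methoxymethoxy)-3-nitro-2,3-dihydro-1-benzofuran-2-yl]-3-methoxybut-2-enoate F2 as a diastereomer mixture.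
- DBU eliminates nitrous acid to give methyl (E)-4-[4-(benzyloxy)-6-methoxy-5-(methoxymethoxy)-1-benzofuran-2-yl]-3-methoxybut-2-enoate F3.
- LiOH gives (E)-4-[4-(benzyloxy)-6-methoxy-5-(methoxymethoxy)-1-benzofuran-2-yl]-3-methoxybut-2-enoic acid F4.
- Ac2O/NaOAc at reflux closes ring D by intramolecular Friedel–Crafts acylation at furan C3 with enol acetylation, giving 9-(benzyloxy)-3,7-dimethoxy-8-(methoxymethoxy)dibenzofuran-1-yl acetate F5.
- K2CO3/MeOH then returns 17.

Step 19. The bay phenoxide, flanked by the C8 acetal and, across the bay, by the C1 methoxy group, must attack a carbon flanked by formyl and bromine; the substitution may be slow, and prolonged heating would allow aryloxide exchange at the other activated carbon. The fallback sets out from 19 and 24, returns at 27, and inverts the order of the two substitutions. The hindered phenoxide of 19 is first combined with an excess of the symmetric difluoride 24, the most electrophilic and least hindered partner (Cs2CO3, DMF, rt), to give 5-bromo-4-fluoro-6-{[1,3,7-trimethoxy-8-(methoxymethoxy)dibenzofuran-9-yl]oxy}benzene-1,3-dicarbaldehyde F6. The unhindered phenol 25 then displaces the second activated fluoride (Cs2CO3, DMF, rt) to give 27.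

**Further compounds**

F1 | step 9 | 3-(benzyloxy)-2-[(E)-2-(dimethylamino)-1-nitroethenyl]-5-methoxy-4-(methoxymethoxy)phenyl methanesulfonate | CN(C)/C=C(\c1c(OS(C)(=O)=O)cc(OC)c(OCOC)c1OCc1ccccc1)/[N+](=O)[O-]
F2 | step 12 | methyl (E)-4-[4-(benzyloxy)-6-methoxy-5-(methoxymethoxy)-3-nitro-2,3-dihydro-1-benzofuran-2-yl]-3-methoxybut-2-enoate (diastereomer mixture) | COC(=O)/C=C(\CC1Oc2cc(OC)c(OCOC)c(OCc3ccccc3)c2C1[N+](=O)[O-])OC
F3 | step 12 | methyl (E)-4-[4-(benzyloxy)-6-methoxy-5-(methoxymethoxy)-1-benzofuran-2-yl]-3-methoxybut-2-enoate | COC(=O)/C=C(\Cc1cc2c(OCc3ccccc3)c(OCOC)c(OC)cc2o1)OC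
F4 | step 12 | (E)-4-[4-(benzyloxy)-6-methoxy-5-(methoxymethoxy)-1-benzofuran-2-yl]-3-methoxybut-2-enoic acid | OC(=O)/C=C(\Cc1cc2c(OCc3ccccc3)c(OCOC)c(OC)cc2o1)OC
F5 | step 12 | 9-(benzyloxy)-3,7-dimethoxy-8-(methoxymethoxy)dibenzofuran-1-yl acetate | COc1cc(OC(C)=O)c2c(c1)oc1cc(OC)c(OCOC)c(OCc3ccccc3)c12
F6 | step 19 | 5-bromo-4-fluoro-6-{[1,3,7-trimethoxy-8-(methoxymethoxy)dibenzofuran-9-yl]oxy}benzene-1,3-dicarbaldehyde | COc1cc(OC)c2c(c1)oc1cc(OC)c(OCOC)c(Oc3c(C=O)cc(C=O)c(F)c3Br)c12
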